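The pyranone ring C is opened at O1–C2 and C4–C4a, which leads back to an aryl cinnamate in which the C4 acyl carbon hangs on O1 as an ester. The plan exploits the 1,3-relationship of O1 and C4a across C8a of ring A: C4a is the only free carbon ortho to O1, since C8 carries the prenyl group. In the key step iodine–lithium exchange at C4a triggers an anionic Fries acyl shift from O1 to C4a, and the liberated O1 then closes ring C onto C2 by a catalyst-controlled oxa-Michael addition that sets the 2S centre. The precursor is the o-iodoaryl ester of the MOM-protected, prenylated A-ring phenol with the prenylated B-ring cinnamic acid.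

Key step: step 8

Remark: the bifunctional thiourea derived from 9-amino-9-deoxy-epi-quinidine is assumed to give the 2S sense of ring closure; if the opposite sense is found, its quinine-derived pseudoenantiomer is used under the same conditions. (Prenyl = 3-methylbut-2-en-1-yl; MOM = methoxymethyl.)

Step 1
Reactants: 1 phloroglucinol (benzene-1,3,5-triol)
Product: 2 3,5-bis(methoxymethoxy)phenol
Conditions: MOMCl (2.0 equiv), i-Pr2NEt (2.2 equiv), DMF, 0 °C → rt
Reagents that add atoms: chloromethyl methyl ether (MOMCl), COCCl
Why: Williamson-type O-alkylation with two equivalents of the α-chloro ether should stop largely at the bis-ether, which is a single compound because the three hydroxyls are equivalent and is separated from mono- and tris-ether by chromatography.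

Step 2
Reactants: 2 3,5-bis(methoxymethoxy)phenol
Product: 3 2-iodo-3,5-bis(methoxymethoxy)phenol
Conditions: NIS (1.0 equiv), CH2Cl2, −40 → 0 °C, dark
Reagents that add atoms: N-iodosuccinimide (NIS), O=C1CCC(=O)N1I
Why: electrophilic aromatic iodination of the highly activated ring should go ortho to the free hydroxyl (two equivalent positions), as is usual for 3,5-dialkoxyphenols, because the para carbon is flanked by two OMOM groups, and the neutral conditions leave the acetals intact.

Step 3
Reactants: 3 2-iodo-3,5-bis(methoxymethoxy)phenol
Product: 4 2-iodo-3,5-bis(methoxymethoxy)-6-prenylphenol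
Conditions: NaH (1.1 equiv), toluene, 0 °C; prenyl bromide (1.2 equiv), rt → 40 °C
Reagents that add atoms: prenyl bromide (1-bromo-3-methylbut-2-ene), CC(C)=CCBr
Why: ortho C-alkylation of a sodium phenoxide held as a tight ion pair in a non-polar solvent should deliver the allyl halide by SN2 at its primary carbon to the only free ortho position, giving the linear prenyl group next to the phenol oxygen, with the O-prenyl ether as a separable by-product.

Step 4
Reactants: 5 4-hydroxybenzaldehyde
Product: 6 4-hydroxy-3-prenylbenzaldehyde
Conditions: prenyl bromide (1.0 equiv), 10% aq. KOH, rt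
Reagents that add atoms: prenyl bromide (1-bromo-3-methylbut-2-ene), CC(C)=CCBr
Why: C-alkylation of the phenoxide in water, where hydrogen bonding shields the oxygen, is the known direct route to this ortho-prenylphenol (the para position is blocked by the formyl group), and O-alkylated and doubly alkylated material is removed by chromatography.

Step 5
Reactants: 6 4-hydroxy-3-prenylbenzaldehyde
Product: 7 4-(methoxymethoxy)-3-prenylbenzaldehyde
Conditions: MOMCl (1.3 equiv), i-Pr2NEt (1.5 equiv), CH2Cl2, 0 °C → rt
Reagents that add atoms: chloromethyl methyl ether (MOMCl), COCCl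
Why: Williamson-type O-alkylation of the single phenol gives the MOM ether, which masks the acidic OH for the esterification and organolithium steps and is removed together with the other two acetals at the end.

Step 6
Reactants: 7 4-(methoxymethoxy)-3-prenylbenzaldehyde
Product: 8 (E)-3-[4-(methoxymethoxy)-3-prenylphenyl]prop-2-enoic acid
Conditions: malonic acid (2 equiv), pyridine, piperidine (0.1 equiv), 90 °C
Reagents that add atoms: malonic acid, OC(=O)CC(=O)O
Why: Knoevenagel–Doebner condensation with decarboxylation should give the E-cinnamic acid directly, and the basic medium is harmless to the MOM ether and the prenyl group.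

Step 7
Reactants: 4 2-iodo-3,5-bis(methoxymethoxy)-6-prenylphenol, 8 (E)-3-[4-(methoxymethoxy)-3-prenylphenyl]prop-2-enoic acid
Product: 9 2-iodo-3,5-bis(methoxymethoxy)-6-prenylphenyl (E)-3-[4-(methoxymethoxy)-3-prenylphenyl]prop-2-enoate
Conditions: DCC (1.2 equiv), DMAP (0.2 equiv), CH2Cl2, 0 °C → rt
Reagents that add atoms: none
Why: Steglich esterification through the acylpyridinium ion should acylate the hindered phenol under neutral conditions and so builds the temporary O1–C4 ester bond that ties the cinnamoyl unit to the correct oxygen.

Step 8
Reactants: 9 2-iodo-3,5-bis(methoxymethoxy)-6-prenylphenyl (E)-3-[4-(methoxymethoxy)-3-prenylphenyl]prop-2-enoate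
Product: 13 (2S)-5,7-bis(methoxymethoxy)-2-[4-(methoxymethoxy)-3-prenylphenyl]-8-prenylchroman-4-one, via ortho-lithiated aryl ester 10 (not isolated), via lithium phenoxide of the chalcone 11 (not isolated), via 2'-hydroxychalcone 12 (not isolated)
Conditions: n-BuLi (1.05 equiv), THF, −100 °C, 15 min; AcOH (1.05 equiv), −100 °C → rt; THF replaced by toluene, lithium salts filtered off; then 9-amino-9-deoxy-epi-quinidine 3,5-bis(trifluoromethyl)phenyl thiourea (10 mol%), toluene, 0 °C
Reagents that add atoms: none
Why: Iodine–lithium exchange at −100 °C should be faster than addition of n-BuLi to the ester and places lithium on C4a, whose carbanion attacks the neighbouring ester carbonyl through a four-membered alkoxide that collapses to the ketone (anionic ortho-Fries 1,3-O→C acyl shift), so that the C4–C4a bond forms while the O1–C4 ester bond breaks and O1 is released as phenoxide 11. Protonation gives 2'-hydroxychalcone 12, which the bifunctional catalyst closes by intramolecular oxa-Michael addition: the quinuclidine nitrogen activates the O1–H as a general base while the thiourea hydrogen-bonds the enone carbonyl, and O1 adds to C2 in a 6-endo-trig closure of the pyranone ring C. The closest known reaction types are the halogen–metal-exchange-induced anionic Fries rearrangement of o-iodoaryl esters and the cinchona-alkaloid-catalysed asymmetric cyclisation of 2'-hydroxychalcones to flavanones. The C2 stereocentre is set under catalyst control, the chiral pocket of the thiourea exposing one enantiotopic face of the E-enone to O1 (2S by the remark above). No regioselectivity is demanded of the reagents, because the acyl group can only be delivered to the lithiated ortho carbon C4a (the other ortho carbon C8 bears the prenyl group) and only O1 is unprotected, O5 and O7 being MOM ethers, which rules out the 6-prenyl isomer; the 5-OMOM group next to the carbonyl also biases the chalcone–flavanone equilibrium toward the closed form and so limits erosion by retro-Michael opening.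

Step 9
Reactants: 13 (2S)-5,7-bis(methoxymethoxy)-2-[4-(methoxymethoxy)-3-prenylphenyl]-8-prenylchroman-4-one
Product: 14 Euchrestaflavanone A, (2S)-5,7-dihydroxy-2-(4-hydroxy-3-prenylphenyl)-8-prenylchroman-4-one
Conditions: 3 M aq. HCl/MeOH (1:4), 45 °C, stopped at full conversion
Reagents that add atoms: none
Why: acid-catalysed acetal methanolysis through the methoxymethyl oxocarbenium ion should free all three phenols in one operation, C2 is not expected to epimerise because ring opening to the chalcone needs base, and the moderate temperature and short exposure are chosen to spare the prenyl double bonds.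

Compound list
1 | phloroglucinol (benzene-1,3,5-triol) | Oc1cc(O)cc(O)c1 | starting material
2 | 3,5-bis(methoxymethoxy)phenol | COCOc1cc(O)cc(OCOC)c1 | intermediate
3 | 2-iodo-3,5-bis(methoxymethoxy)phenol | Oc1cc(OCOC)cc(OCOC)c1I | intermediate
4 | 2-iodo-3,5-bis(methoxymethoxy)-6-prenylphenol | CC(C)=CCc1c(O)c(I)c(OCOC)cc1OCOC | intermediate
5 | 4-hydroxybenzaldehyde | O=Cc1ccc(O)cc1 | starting material
6 | 4-hydroxy-3-prenylbenzaldehyde | CC(C)=CCc1cc(C=O)ccc1O | intermediate
7 | 4-(methoxymethoxy)-3-prenylbenzaldehyde | CC(C)=CCc1cc(C=O)ccc1OCOC | intermediate
8 | (E)-3-[4-(methoxymethoxy)-3-prenylphenyl]prop-2-enoic acid | CC(C)=CCc1cc(/C=C/C(=O)O)ccc1OCOC | intermediate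
9 | 2-iodo-3,5-bis(methoxymethoxy)-6-prenylphenyl (E)-3-[4-(methoxymethoxy)-3-prenylphenyl]prop-2-enoate | CC(C)=CCc1cc(/C=C/C(=O)Oc2c(I)c(OCOC)cc(OCOC)c2CC=C(C)C)ccc1OCOC | intermediate
10 | ortho-lithiated aryl ester (lithium in place of iodine, not isolated) | CC(C)=CCc1cc(/C=C/C(=O)Oc2c([Li])c(OCOC)cc(OCOC)c2CC=C(C)C)ccc1OCOC | intermediate
11 | lithium phenoxide of the chalcone (not isolated) | CC(C)=CCc1cc(/C=C/C(=O)c2c(O[Li])c(CC=C(C)C)c(OCOC)cc2OCOC)ccc1OCOC | intermediate
12 | (E)-1-[2-hydroxy-4,6-bis(methoxymethoxy)-3-prenylphenyl]-3-[4-(methoxymethoxy)-3-prenylphenyl]prop-2-en-1-one (not isolated) | CC(C)=CCc1cc(/C=C/C(=O)c2c(O)c(CC=C(C)C)c(OCOC)cc2OCOC)ccc1OCOC | intermediate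
13 | (2S)-5,7-bis(methoxymethoxy)-2-[4-(methoxymethoxy)-3-prenylphenyl]-8-prenylchroman-4-one | CC(C)=CCc1cc([C@@H]2CC(=O)c3c(OCOC)cc(OCOC)c(CC=C(C)C)c3O2)ccc1OCOC | intermediate
14 | Euchrestaflavanone A, (2S)-5,7-dihydroxy-2-(4-hydroxy-3-prenylphenyl)-8-prenylchroman-4-one | CC(C)=CCc1cc([C@@H]2CC(=O)c3c(O)cc(O)c(CC=C(C)C)c3O2)ccc1O | target

Total step count: 9. Longest linear sequence: 6 steps (steps 1, 2, 3, 7, 8, 9 or steps 4, 5, 6, 7, 8, 9).

Steps most likely to fail

Step 8. Facial selectivity in the oxa-Michael closure may be poor, because the enone carries no second activating group and any lithium salt carried over can promote an uncatalysed, unselective closure. The closed product can also slowly reopen and reclose in the presence of the amine catalyst. Fallback: stereocontrol by resolution instead of catalysis. Setting out from 9, the same exchange and acyl shift are run, but the lithium phenoxide 11 is warmed to room temperature after addition of MeOH, where it should close without facial control to the racemic tris-MOM flavanone F1. Preparative HPLC on an amylose tris(3,5-dimethylphenylcarbamate) stationary phase then separates the enantiomers, and the 2S enantiomer re-enters the route as 13. The unwanted 2R enantiomer F2 can be returned to F1 by base-mediated ring opening and re-closure (DBU, MeOH) and resolved again.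

Step 3. O-alkylation of the ambident phenoxide may outrun ortho C-alkylation, and the iodine next to the oxygen adds steric hindrance. Fallback: the prenyl group is put on carbon before the oxygens are differentiated. Setting out from 1, direct C-prenylation of the triol (prenyl bromide, 10% aq. KOH, 0 °C → rt, phloroglucinol in excess) gives 2-prenylphloroglucinol F3. Bis-etherification (MOMCl 2.0 equiv, i-Pr2NEt, DMF, 0 °C) should give 3,5-bis(methoxymethoxy)-2-prenylphenol F4, since the unhindered hydroxyl para to the prenyl group reacts first and either of the two equivalent flanking hydroxyls second. Iodination of F4 with NIS at −78 °C, where the ring should be far more reactive than the trisubstituted alkene, then places iodine on the remaining carbon ortho to the free hydroxyl and comes back to the route at 4.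

Step 9. The freed 7-OH and 4'-OH may add under acid catalysis across the neighbouring prenyl double bonds (chroman formation) before the last acetal is cleaved, and long heating in acid may erode C2. Fallback: the acetals are exchanged for silyl ethers under non-protic conditions and the silyl ethers are then removed with buffered fluoride. Setting out from 13, TESOTf and 2,2'-bipyridyl (CH2Cl2, 0 °C → rt) should convert the three aryl MOM ethers into the tris(triethylsilyl) ether F5. TBAF buffered with AcOH (THF, 0 °C) then cleaves the aryl silyl ethers without base-induced ring opening and comes back to the route at 14.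

Further compounds
F1 | step 8 | racemic 5,7-bis(methoxymethoxy)-2-[4-(methoxymethoxy)-3-prenylphenyl]-8-prenylchroman-4-one | CC(C)=CCc1cc(C2CC(=O)c3c(OCOC)cc(OCOC)c(CC=C(C)C)c3O2)ccc1OCOC
F2 | step 8 | (2R)-5,7-bis(methoxymethoxy)-2-[4-(methoxymethoxy)-3-prenylphenyl]-8-prenylchroman-4-one | CC(C)=CCc1cc([C@H]2CC(=O)c3c(OCOC)cc(OCOC)c(CC=C(C)C)c3O2)ccc1OCOC
F3 | step 3 | 2-prenylphloroglucinol (2-(3-methylbut-2-en-1-yl)benzene-1,3,5-triol) | CC(C)=CCc1c(O)cc(O)cc1O
F4 | step 3 | 3,5-bis(methoxymethoxy)-2-prenylphenol | CC(C)=CCc1c(O)cc(OCOC)cc1OCOC
F5 | step 9 | (2S)-5,7-bis(triethylsilyloxy)-2-[4-(triethylsilyloxy)-3-prenylphenyl]-8-prenylchroman-4-one | CC(C)=CCc1cc([C@@H]2CC(=O)c3c(O[Si](CC)(CC)CC)cc(O[Si](CC)(CC)CC)c(CC=C(C)C)c3O2)ccc1O[Si](CC)(CC)CC
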